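The tetrahydrofuran ring (O1; C2 benzyl, C3 OH, C4 CH2OH, C5 aryl) is treated as a reduced γ-lactone. Its C2, C3, C4 and the hydroxymethyl carbon on C4 are the four carbons of (S)-malic acid, the malate carbinol being C3. In one operation the dianion of diisopropyl (S)-malate adds to the aryl aldehyde that carries the cis-dihydrobenzofuran (C4–C5 bond), and the aldolate oxygen closes onto the ester next to the carbinol (O1–C2 bond). The purchased C3 centre relays C4 and C5. C2 is set later by hydrogenation of a benzylidene enol ether made from the lactone. The aldehyde arises from a cis-selective asymmetric rhodium-carbene C–H insertion.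

Key step: step 8

Remark: the 2-aryl-3-(hydroxymethyl)-2,3-dihydrobenzofuran of the target is the cis isomer (2R,3R), so strong acid and strong base are avoided once it is made. The sense of induction of Rh2(S-PTTL)4 is assumed from its behaviour with related aryldiazoacetates; if it proves opposite, the enantiomeric catalyst is used.

Step 1
Reactants: 1 4-(benzyloxy)-3-methoxybenzyl alcohol
Product: 2 4-(benzyloxy)-3-methoxybenzyl chloride
Conditions: SOCl2, CH2Cl2, 0 °C → rt; used crude
Reagents that add atoms: thionyl chloride O=S(Cl)Cl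
Why: Chlorodehydroxylation of an electron-rich benzylic alcohol through its chlorosulfite should be fast at 0 °C, and no stereocentre is involved.

Step 2
Reactants: 3 methyl 4-hydroxy-3-iodo-5-methoxybenzoate; 2 4-(benzyloxy)-3-methoxybenzyl chloride
Product: 4 methyl 4-{[4-(benzyloxy)-3-methoxybenzyl]oxy}-3-iodo-5-methoxybenzoate
Conditions: K2CO3, KI (cat.), DMF, 60 °C
Reagents that add atoms: none
Why: Williamson ether synthesis, in which the phenoxide of 3 displaces the benzylic chloride under iodide catalysis while ester and aryl iodide are inert to K2CO3.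

Step 3
Reactants: 4 aryl iodide; 5 ethyl diazoacetate
Product: 6 ethyl 2-diazo-2-[2-{[4-(benzyloxy)-3-methoxybenzyl]oxy}-3-methoxy-5-(methoxycarbonyl)phenyl]acetate
Conditions: Pd(PPh3)4 (5 mol %), Ag2CO3 (0.5 equiv), Et3N, toluene, rt
Reagents that add atoms: none
Why: Palladium-catalysed cross-coupling of an aryl iodide with the C–H bond of a diazo ester, in which the diazo group is retained, should give the donor/acceptor diazo compound directly.

Step 4
Reactants: 6 aryldiazoacetate
Product: 7 3-ethyl 5-methyl (2R,3S)-2-[4-(benzyloxy)-3-methoxyphenyl]-7-methoxy-2,3-dihydro-1-benzofuran-3,5-dicarboxylate (2,3-cis)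
Conditions: Rh2(S-PTTL)4 (dirhodium tetrakis[N-phthaloyl-(S)-tert-leucinate], 1 mol %), toluene, −60 °C
Reagents that add atoms: none
Why: Intramolecular 1,5 C–H insertion of the rhodium carbene into the activated benzylic ether C–H bond closes the dihydrobenzofuran; carboxylate catalysts of this type are known to favour the cis-2-aryl-3-carboxylate, and the chiral ligand sphere sets both new centres, expected as (2R,3S).

Step 5
Reactants: 7 cis diester
Product: 8 [(2R,3R)-2-[4-(benzyloxy)-3-methoxyphenyl]-7-methoxy-2,3-dihydro-1-benzofuran-3,5-diyl]dimethanol (2,3-cis)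
Conditions: LiAlH4, THF, −40 → 0 °C; Rochelle salt work-up
Reagents that add atoms: none
Why: Hydride reduction of both esters at low temperature should be faster than enolisation of the cis ester, so the 2,3-cis relationship is expected to survive.

Step 6
Reactants: 8 diol
Product: 9 (2R,3R)-2-[4-(benzyloxy)-3-methoxyphenyl]-3-(hydroxymethyl)-7-methoxy-2,3-dihydro-1-benzofuran-5-carbaldehyde
Conditions: MnO2 (activated, excess), CH2Cl2, rt
Reagents that add atoms: none
Why: MnO2 oxidises benzylic but not saturated primary alcohols, so only the aryl carbinol should become the aldehyde.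

Step 7
Reactants: 9 hydroxy aldehyde
Product: 10 (2R,3R)-2-[4-(benzyloxy)-3-methoxyphenyl]-3-{[(tert-butyldimethylsilyl)oxy]methyl}-7-methoxy-2,3-dihydro-1-benzofuran-5-carbaldehyde
Conditions: TBSCl, imidazole, DMF, rt
Reagents that add atoms: tert-butyldimethylsilyl chloride CC(C)(C)[Si](C)(C)Cl
Why: Standard silylation of the primary alcohol removes the only acidic proton of the aldehyde partner before the dianion chemistry.

Step 8
Reactants: 11 diisopropyl (S)-malate; 10 silyl-protected aldehyde
Product: 14 propan-2-yl (2S,3S,4S)-2-aryl-4-hydroxy-5-oxooxolane-3-carboxylate (all-trans lactone; aryl = the dihydrobenzofuran-5-yl group of 10), via dilithium alkoxide–enolate 12 (not isolated), via dilithium aldolate 13 (not isolated)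
Conditions: 11 (1.3 equiv), LiN(SiMe3)2 (2.7 equiv), THF, −78 → −20 °C; then 10, −78 → 0 °C; AcOH quench at 0 °C
Reagents that add atoms: none
Why: Fráter–Seebach-type aldol addition followed by lactonisation: LiN(SiMe3)2 converts 11 into the chelated alkoxide–enolate 12, whose enolate carbon (future C4) adds to the aldehyde carbon of 10 (future C5), and the aldolate oxygen (O1) of 13 then attacks the ester carbonyl next to the carbinol (future C2) and expels isopropoxide. The closest known reactions are the alkylations and hydroxyalkylations of malate dianions, which give γ-lactones with carbonyl electrophiles. The ring closes by 5-exo-trig acyl substitution; attack on the other ester would need a four-membered ring and is not expected. C4 is set by approach of the aldehyde to the enolate face anti to the lithium alkoxide substituent of the six-membered chelate (1,2-induction from the purchased C3), and C5 by a closed Zimmerman–Traxler transition state of the chelation-fixed (Z)-O-enolate with the aryl group equatorial, which places aryl and ester trans on the ring. The step needs π-facial selectivity on both partners; the chelate secures the first, and the all-trans lactone should also be the thermodynamic sink because C4 remains epimerisable next to its ester. Warming only to 0 °C and an acetic acid quench should spare the silyl ether and the cis-dihydrobenzofuran.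

Step 9
Reactants: 14 hydroxy lactone
Product: 15 tert-butyldimethylsilyl ether of 14 (same configuration, all-trans)
Conditions: TBSOTf, 2,6-lutidine, CH2Cl2, −78 → 0 °C
Reagents that add atoms: tert-butyldimethylsilyl trifluoromethanesulfonate CC(C)(C)[Si](C)(C)OS(=O)(=O)C(F)(F)F
Why: Silylation with a silyl triflate and a hindered pyridine base should protect the α-hydroxy lactone without enolisation.

Step 10
Reactants: 2 4-(benzyloxy)-3-methoxybenzyl chloride; 15 silyloxy lactone
Product: 17 lactol (2-[4-(benzyloxy)-3-methoxybenzyl]-2-hydroxy tetrahydrofuran; hemiketal carbon unassigned; other centres as in 15), via benzylic Grignard reagent 16 (not isolated)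
Conditions: 2, Mg turnings, THF, 0 °C (slow addition); then 15, THF, −78 °C; aq. NH4Cl at −78 °C
Reagents that add atoms: none
Why: Mono-addition of a benzylic Grignard reagent to a γ-lactone at −78 °C should stop at the magnesium hemiketal, as with sugar lactones, and the strained α-silyloxy lactone is expected to react before the hindered isopropyl ester.

Step 11
Reactants: 17 lactol
Product: 18 (Z)-2-[4-(benzyloxy)-3-methoxybenzylidene] tetrahydrofuran (exocyclic enol ether; C3 OTBS, C4 CO2iPr, C5 aryl as in 15)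
Conditions: (CF3CO)2O, pyridine, CH2Cl2, 0 °C → rt
Reagents that add atoms: none
Why: Trifluoroacetylation of the hemiketal hydroxyl, ionisation to the oxocarbenium ion and loss of a benzylic proton should give the aryl-conjugated exocyclic enol ether, as in exo-glycal formation.

Step 12
Reactants: 18 enol ether ester
Product: 19 primary alcohol (C4 CH2OH; enol ether, silyl and benzyl ethers unchanged)
Conditions: LiAlH4, THF, −20 → 0 °C; Rochelle salt work-up
Reagents that add atoms: none
Why: LiAlH4 should reduce the isopropyl ester to the primary alcohol while enol ether, silyl ethers and benzyl ethers are inert.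

Step 13
Reactants: 19 enol ether alcohol
Product: 20 bis-silyl ether of the target (both phenols free; C3 OTBS and dihydrobenzofuran CH2OTBS; THF centres as in the target)
Conditions: H2 (1 atm), Pd/C, NaHCO3, EtOAc, rt
Reagents that add atoms: none
Why: Heterogeneous hydrogenation should deliver hydrogen to C2 from the face of the C4 hydroxymethyl group, opposite the allylic silyloxy group and the C5 aryl group, which sets C2 with the benzyl group cis to C3–O and C5–aryl; the two phenolic benzyl ethers are cleaved in the same operation.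

Step 14
Reactants: 20 bis-silyl ether
Product: 21 (2S,3S,4S,5S)-2-(4-hydroxy-3-methoxybenzyl)-5-[(2R,3R)-2-(4-hydroxy-3-methoxyphenyl)-3-(hydroxymethyl)-7-methoxy-2,3-dihydro-1-benzofuran-5-yl]-4-(hydroxymethyl)oxolan-3-ol (CNP0179668.1)
Conditions: Bu4NF, AcOH, THF, rt → 40 °C
Reagents that add atoms: none
Why: Fluoride should cleave both silyl ethers, and acetic acid buffering keeps the free phenols and the cis-dihydrobenzofuran out of basic conditions.

Compound list
1 | 4-(benzyloxy)-3-methoxybenzyl alcohol | OCc1ccc(OCc2ccccc2)c(OC)c1 | starting material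
2 | 4-(benzyloxy)-3-methoxybenzyl chloride | ClCc1ccc(OCc2ccccc2)c(OC)c1 | intermediate
3 | methyl 4-hydroxy-3-iodo-5-methoxybenzoate | COC(=O)c1cc(I)c(O)c(OC)c1 | starting material
4 | methyl 4-{[4-(benzyloxy)-3-methoxybenzyl]oxy}-3-iodo-5-methoxybenzoate | COC(=O)c1cc(I)c(OCc2ccc(OCc3ccccc3)c(OC)c2)c(OC)c1 | intermediate
5 | ethyl diazoacetate | CCOC(=O)C=[N+]=[N-] | starting material
6 | ethyl 2-diazo-2-[2-{[4-(benzyloxy)-3-methoxybenzyl]oxy}-3-methoxy-5-(methoxycarbonyl)phenyl]acetate | CCOC(=O)C(=[N+]=[N-])c1cc(C(=O)OC)cc(OC)c1OCc1ccc(OCc2ccccc2)c(OC)c1 | intermediate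
7 | 3-ethyl 5-methyl (2R,3S)-2-[4-(benzyloxy)-3-methoxyphenyl]-7-methoxy-2,3-dihydro-1-benzofuran-3,5-dicarboxylate (cis) | COC(=O)c1cc(OC)c2c(c1)[C@H](C(=O)OCC)[C@H](c1ccc(OCc3ccccc3)c(OC)c1)O2 | intermediate
8 | [(2R,3R)-2-[4-(benzyloxy)-3-methoxyphenyl]-7-methoxy-2,3-dihydro-1-benzofuran-3,5-diyl]dimethanol (cis) | OCc1cc(OC)c2c(c1)[C@H](CO)[C@H](c1ccc(OCc3ccccc3)c(OC)c1)O2 | intermediate
9 | (2R,3R)-2-[4-(benzyloxy)-3-methoxyphenyl]-3-(hydroxymethyl)-7-methoxy-2,3-dihydro-1-benzofuran-5-carbaldehyde | O=Cc1cc(OC)c2c(c1)[C@H](CO)[C@H](c1ccc(OCc3ccccc3)c(OC)c1)O2 | intermediate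
10 | (2R,3R)-2-[4-(benzyloxy)-3-methoxyphenyl]-3-{[(tert-butyldimethylsilyl)oxy]methyl}-7-methoxy-2,3-dihydro-1-benzofuran-5-carbaldehyde | O=Cc1cc(OC)c2c(c1)[C@H](CO[Si](C)(C)C(C)(C)C)[C@H](c1ccc(OCc3ccccc3)c(OC)c1)O2 | intermediate
11 | diisopropyl (S)-malate | CC(C)OC(=O)C[C@H](O)C(=O)OC(C)C | starting material
12 | dilithium alkoxide–enolate of 11 (chelated (Z)-O-enolate, formed in situ) | [Li+].[Li+].CC(C)OC(=O)[C@@H]([O-])/C=C(\[O-])OC(C)C | intermediate
13 | dilithium aldolate (open-chain adduct of 12 and 10, formed in situ) | [Li+].[Li+].[O-][C@H](c1cc(OC)c2c(c1)[C@H](CO[Si](C)(C)C(C)(C)C)[C@H](c1ccc(OCc3ccccc3)c(OC)c1)O2)[C@@H](C(=O)OC(C)C)[C@H]([O-])C(=O)OC(C)C | intermediate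
14 | propan-2-yl (2S,3S,4S)-2-aryl-4-hydroxy-5-oxooxolane-3-carboxylate, all-trans, aryl = dihydrobenzofuran-5-yl group of 10 | O1[C@H](c2cc(OC)c3c(c2)[C@H](CO[Si](C)(C)C(C)(C)C)[C@H](c2ccc(OCc4ccccc4)c(OC)c2)O3)[C@@H](C(=O)OC(C)C)[C@H](O)C1=O | intermediate
15 | tert-butyldimethylsilyl ether of 14 | O1[C@H](c2cc(OC)c3c(c2)[C@H](CO[Si](C)(C)C(C)(C)C)[C@H](c2ccc(OCc4ccccc4)c(OC)c2)O3)[C@@H](C(=O)OC(C)C)[C@H](O[Si](C)(C)C(C)(C)C)C1=O | intermediate
16 | [4-(benzyloxy)-3-methoxybenzyl]magnesium chloride (formed in situ) | Cl[Mg]Cc1ccc(OCc2ccccc2)c(OC)c1 | intermediate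
17 | lactol from addition of 16 to the lactone carbonyl of 15 (hemiketal carbon unassigned) | O1[C@H](c2cc(OC)c3c(c2)[C@H](CO[Si](C)(C)C(C)(C)C)[C@H](c2ccc(OCc4ccccc4)c(OC)c2)O3)[C@@H](C(=O)OC(C)C)[C@H](O[Si](C)(C)C(C)(C)C)C1(O)Cc5ccc(OCc6ccccc6)c(OC)c5 | intermediate
18 | (Z)-benzylidene exocyclic enol ether, isopropyl ester | O1[C@H](c2cc(OC)c3c(c2)[C@H](CO[Si](C)(C)C(C)(C)C)[C@H](c2ccc(OCc4ccccc4)c(OC)c2)O3)[C@@H](C(=O)OC(C)C)[C@H](O[Si](C)(C)C(C)(C)C)/C1=C/c5ccc(OCc6ccccc6)c(OC)c5 | intermediate
19 | (Z)-benzylidene exocyclic enol ether, C4 hydroxymethyl | O1[C@H](c2cc(OC)c3c(c2)[C@H](CO[Si](C)(C)C(C)(C)C)[C@H](c2ccc(OCc4ccccc4)c(OC)c2)O3)[C@@H](CO)[C@H](O[Si](C)(C)C(C)(C)C)/C1=C/c5ccc(OCc6ccccc6)c(OC)c5 | intermediate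
20 | bis(tert-butyldimethylsilyl) ether of the target (C3–O and dihydrobenzofuran CH2–O silylated, phenols free) | O1[C@H](c2cc(OC)c3c(c2)[C@H](CO[Si](C)(C)C(C)(C)C)[C@H](c2ccc(O)c(OC)c2)O3)[C@@H](CO)[C@H](O[Si](C)(C)C(C)(C)C)[C@@H]1Cc5ccc(O)c(OC)c5 | intermediate
21 | (2S,3S,4S,5S)-2-(4-hydroxy-3-methoxybenzyl)-5-[(2R,3R)-2-(4-hydroxy-3-methoxyphenyl)-3-(hydroxymethyl)-7-methoxy-2,3-dihydro-1-benzofuran-5-yl]-4-(hydroxymethyl)oxolan-3-ol | COc1cc(C[C@@H]2O[C@H](c3cc(OC)c4c(c3)[C@H](CO)[C@H](c3ccc(O)c(OC)c3)O4)[C@@H](CO)[C@@H]2O)ccc1O | target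

Total step count: 14. Longest linear sequence: 14 steps (1 → 21; compound 2 is used in steps 2 and 10, and 3, 5 and 11 enter as starting materials).

Steps most likely to fail

Step 8. Facial control at the aldehyde carbonyl may be incomplete, giving C5 epimers, or ring closure of the aldolate may stall. The fallback sets out from 10 and 11 and returns at 14. The aldol is run at −78 °C and quenched cold to take the open-chain adducts, the diisopropyl (2S)-2-hydroxy-3-[aryl(hydroxy)methyl]butanedioate mixture F1. MnO2 oxidises only the benzylic carbinol and gives the aroyl succinate F2. Transfer hydrogenation with RuCl(p-cymene)[(S,S)-TsDPEN] and HCO2H/Et3N sets the carbinol centre under reagent control and gives the (S)-carbinol F3. PPTS in warm toluene closes the lactone, and a trace of DBU settles the ester-bearing carbon trans, which returns to 14.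

Step 13. Hydrogen delivery to the exocyclic enol ether may discriminate poorly between the two faces, or the ring benzylic C–O bonds may undergo hydrogenolysis while the benzyl ethers are removed. The fallback sets out from 19 and returns at 20. Hydroxyl-directed homogeneous hydrogenation with [Ir(cod)(PCy3)(py)]PF6 and H2 in CH2Cl2 uses the C4 hydroxymethyl group, held on the required face, to deliver hydrogen to C2 and gives the saturated bis(benzyl ether) F4. Brief transfer hydrogenolysis (Pd/C, 1,4-cyclohexadiene, EtOH) then removes the two phenolic benzyl groups to reach 20.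

Step 3. Oxidative addition next to the bulky benzyloxy group may be slow, and the diazo group may be lost through carbene dimerisation. The fallback sets out from 4 and returns at 6. Negishi-type coupling of 4 with the Reformatsky reagent BrZnCH2CO2Et (Pd(dba)2, XPhos, THF) gives the arylacetate, ethyl 2-[2-{[4-(benzyloxy)-3-methoxybenzyl]oxy}-3-methoxy-5-(methoxycarbonyl)phenyl]acetate F5. Diazo transfer with p-acetamidobenzenesulfonyl azide and DBU in MeCN gives 6.

Further compounds
F1 | step 8 | diisopropyl (2S)-2-hydroxy-3-[aryl(hydroxy)methyl]butanedioate, mixture at the two new centres (aryl as in 10) | OC(c1cc(OC)c2c(c1)[C@H](CO[Si](C)(C)C(C)(C)C)[C@H](c1ccc(OCc3ccccc3)c(OC)c1)O2)C(C(=O)OC(C)C)[C@H](O)C(=O)OC(C)C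
F2 | step 8 | diisopropyl (2S)-3-aroyl-2-hydroxybutanedioate (β-keto ester, C3 epimerisable) | O=C(c1cc(OC)c2c(c1)[C@H](CO[Si](C)(C)C(C)(C)C)[C@H](c1ccc(OCc3ccccc3)c(OC)c1)O2)C(C(=O)OC(C)C)[C@H](O)C(=O)OC(C)C
F3 | step 8 | diisopropyl (2S)-2-hydroxy-3-[(S)-aryl(hydroxy)methyl]butanedioate | O[C@H](c1cc(OC)c2c(c1)[C@H](CO[Si](C)(C)C(C)(C)C)[C@H](c1ccc(OCc3ccccc3)c(OC)c1)O2)C(C(=O)OC(C)C)[C@H](O)C(=O)OC(C)C
F4 | step 13 | saturated tetrahydrofuran with both phenols still benzylated (C2 benzyl cis to C3 OTBS and C5 aryl) | O1[C@H](c2cc(OC)c3c(c2)[C@H](CO[Si](C)(C)C(C)(C)C)[C@H](c2ccc(OCc4ccccc4)c(OC)c2)O3)[C@@H](CO)[C@H](O[Si](C)(C)C(C)(C)C)[C@@H]1Cc5ccc(OCc6ccccc6)c(OC)c5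
F5 | step 3 | ethyl 2-[2-{[4-(benzyloxy)-3-methoxybenzyl]oxy}-3-methoxy-5-(methoxycarbonyl)phenyl]acetate | CCOC(=O)Cc1cc(C(=O)OC)cc(OC)c1OCc1ccc(OCc2ccccc2)c(OC)c1
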